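The route rests on cutting the sp2–sp2 single bond between C6 of the β-ring (tetrasubstituted C5=C6 alkene) and C7 of the polyene. The key step exploits the fact that C6 is flanked by quaternary C1. A C6 ketone can enolise only toward C5, so actinol linolenate gives one enol triflate with C3 untouched. The partner is a C31 octaen-yne that ends in a terminal C7≡C8 alkyne and already carries the (3'R,6'R) ε-ring ester. One-pot hydrozirconation, zinc transmetalation and palladium coupling set the 7E alkene, forge the hindered C6–C7 bond, complete the decaene chromophore and release the finished diester in the last step.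

Key step: step 12

Assumption: carotenoid numbering is used (C1–C20 for the β half, primed numbers for the ε half), and (4R,6R)-actinol, the all-E C10-dialdehyde and (E)-3-methylpent-2-en-4-yn-1-ol are taken as catalogue carotenoid building blocks; all polyene work is done under argon in dim light.

Step 1
Reactants: 1 (4R,6R)-4-hydroxy-2,2,6-trimethylcyclohexanone (actinol); 2 α-linolenic acid
Product: 3 (1R,5R)-3,3,5-trimethyl-4-oxocyclohexyl (9Z,12Z,15Z)-octadeca-9,12,15-trienoate
Conditions: DCC, DMAP (cat.), CH2Cl2, 0 °C → rt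
Reagents that add atoms: none
Why: Steglich esterification acylates the unhindered secondary hydroxyl without breaking its C–O bond, so the (3R) centre of the chiral-pool ketone is carried over unchanged and the skipped Z-triene sees neither acid nor heat.

Step 2
Reactants: 3 actinol α-linolenate
Product: 4 (1R)-3,5,5-trimethyl-4-(trifluoromethylsulfonyloxy)cyclohex-3-en-1-yl α-linolenate (β-ring enol triflate)
Conditions: Tf2O (1.3 equiv), 2,6-di-tert-butyl-4-methylpyridine (1.5 equiv), CH2Cl2, 0 °C → rt
Reagents that add atoms: triflic anhydride, O=S(=O)(OS(=O)(=O)C(F)(F)F)C(F)(F)F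
Why: Enol triflate formation by O-sulfonylation of the ketone and loss of the only α-hydrogen (C5–H, since C1 is quaternary) gives a single tetrasubstituted C5=C6 regioisomer from either C5 epimer, while the hindered non-nucleophilic pyridine traps the acid and avoids enolate chemistry at the ester α-CH2.

Step 3
Reactants: 5 (±)-α-ionone
Product: 6 (±)-3-oxo-α-ionone, 4-[(1E)-3-oxobut-1-enyl]-3,5,5-trimethylcyclohex-2-en-1-one
Conditions: t-BuOOH (70 % aq., 5 equiv), Rh2(cap)4 (1 mol %), 1,2-dichloroethane, 40 °C
Reagents that add atoms: tert-butyl hydroperoxide, CC(C)(C)OO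
Why: Radical allylic oxidation (tert-butylperoxyl chain under dirhodium caprolactamate catalysis) converts the accessible ring allylic CH2 (C3') into the enone carbonyl, the tertiary C6'–H being shielded by the C1' gem-dimethyl group and the side chain, and the material stays racemic at C6'.

Step 4
Reactants: 6 (±)-3-oxo-α-ionone
Product: 7 (±)-4-[(1E)-3-hydroxy-3-methylpenta-1,4-dien-1-yl]-3,5,5-trimethylcyclohex-2-en-1-one (C9' epimers)
Conditions: vinylMgBr (1.05 equiv), LaCl3·2LiCl (30 mol %), THF, −78 °C; aq. NH4Cl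
Reagents that add atoms: vinylmagnesium bromide, C=C[Mg]Br
Why: Chemoselective Grignard 1,2-addition works because the side-chain methyl ketone is far less hindered than the isophorone-type ring enone (β,β-disubstituted and flanked by a neopentyl CH2), the lanthanum salt suppresses enolisation, and the new C9' carbinol centre forms as an epimer mixture that is erased in step 8.

Step 5
Reactants: 7 (±)-ring-keto vinyl carbinol
Product: 8 (±)-trans-diol, rac-(1R,4R)-4-[(1E)-3-hydroxy-3-methylpenta-1,4-dien-1-yl]-3,5,5-trimethylcyclohex-2-en-1-ol (C9' epimers)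
Conditions: L-Selectride (2.2 equiv), THF, −78 °C; then aq. NaOH, H2O2, 0 °C; chromatography
Reagents that add atoms: none
Why: In this Selectride 1,2-reduction of a β,β-disubstituted cyclohexenone the C6' chain sits pseudoaxial and the opposite ring face is blocked by the axial C1' methyl that is 1,3-related to C3', so the bulky hydride should enter syn to the chain and place the new C3' hydroxyl trans to it (the relative configuration of lutein), any cis isomer being removed by chromatography.

Step 6
Reactants: 8 (±)-trans-diol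
Product: 9 (1R,4R)-4-[(1E)-3-hydroxy-3-methylpenta-1,4-dien-1-yl]-3,5,5-trimethylcyclohex-2-en-1-ol, the (3'R,6'R)-diol (C9' epimers)
Conditions: lipase AK (Pseudomonas fluorescens), vinyl acetate, MTBE, 30 °C, stopped slightly beyond half conversion; chromatography
Reagents that add atoms: none
Why: In this lipase-catalysed kinetic resolution by irreversible transesterification, Kazlauskas' rule with the C2'H2–C1'Me2 flank as the large group predicts faster acylation of the (3'S)-carbinol, so the (3'R,6'R)-diol stays behind and gains enantiopurity as conversion passes one half, which fixes the absolute configuration of C3' and C6' (the tertiary C9' hydroxyl is no lipase substrate).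

Step 7
Reactants: 9 (3'R,6'R)-diol; 2 α-linolenic acid
Product: 10 (1R,4R)-4-[(1E)-3-hydroxy-3-methylpenta-1,4-dien-1-yl]-3,5,5-trimethylcyclohex-2-en-1-yl α-linolenate
Conditions: DCC, DMAP (cat.), CH2Cl2, 0 °C → rt
Reagents that add atoms: none
Why: Steglich esterification is selective for the secondary C3' hydroxyl over the tertiary C9' hydroxyl and proceeds with retention because the C3'–O bond is not broken.

Step 8
Reactants: 10 ε-ring ester carbinol
Product: 11 [(2E,4E)-3-methyl-5-[(1R,4R)-2,6,6-trimethyl-4-(α-linolenoyloxy)cyclohex-2-en-1-yl]penta-2,4-dien-1-yl]triphenylphosphonium bromide (ε-C15 salt)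
Conditions: Ph3P·HBr (1.0 equiv), CH2Cl2, 0 °C → rt
Reagents that add atoms: triphenylphosphine hydrobromide, [Br-].c1ccc(cc1)[PH+](c1ccccc1)c1ccccc1
Why: Ionisation of the tertiary bis-allylic alcohol to a pentadienyl cation and capture by PPh3 at the unhindered terminus C11' (the classical vinyl-ionol to Wittig-salt conversion) erases the C9' epimers and should give mainly the 9'E diene, while the secondary allylic ester ionises far less readily.

Step 9
Reactants: 12 (E)-3-methylpent-2-en-4-yn-1-ol
Product: 13 [(2E)-3-methylpent-2-en-4-yn-1-yl]triphenylphosphonium bromide (C6 salt)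
Conditions: Ph3P·HBr (1.0 equiv), CH2Cl2–MeOH, rt
Reagents that add atoms: triphenylphosphine hydrobromide, [Br-].c1ccc(cc1)[PH+](c1ccccc1)c1ccccc1
Why: The same acid-promoted alcohol-to-phosphonium exchange works on this primary allylic alcohol through its methyl-stabilised allyl cation, attack of PPh3 at the primary terminus keeping the conjugated E-enyne.

Step 10
Reactants: 13 C6 salt; 14 (2E,4E,6E)-2,7-dimethylocta-2,4,6-trienedial (C10-dialdehyde)
Product: 16 (2E,4E,6E,8E,10E)-2,7,11-trimethyltrideca-2,4,6,8,10-pentaen-12-ynal (C16 enynal), via C6 ylide 15 (not isolated)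
Conditions: 14 (3 equiv), NaOMe (1 equiv, slow addition), CH2Cl2–MeOH, 0 °C → rt; then I2 (cat.), CH2Cl2, daylight, rt
Reagents that add atoms: none
Why: Wittig olefination of one aldehyde of the symmetrical dialdehyde (kept in excess) builds C11=C12, and iodine-catalysed photoequilibration at this ester-free stage funnels the 11E/11Z mixture expected from a semistabilised ylide into the all-E enynal.

Step 11
Reactants: 11 ε-C15 salt; 16 C16 enynal
Product: 18 (1R,4R)-3,5,5-trimethyl-4-[(1E,3E,5E,7E,9E,11E,13E,15E)-3,7,12,16-tetramethyloctadeca-1,3,5,7,9,11,13,15-octaen-17-yn-1-yl]cyclohex-2-en-1-yl α-linolenate (C31 octaen-yne), via C15 ylide 17 (not isolated)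
Conditions: 1,2-epoxybutane (solvent and HBr scavenger), reflux (63 °C), Ar, dark; chromatography
Reagents that add atoms: none
Why: Wittig olefination under essentially neutral epoxide-buffered conditions builds C11'=C12' without harming the ester or the C3' and C6' centres, the sterically hindered 11'Z isomer should relax thermally to 11'E at reflux, and the all-E compound is isolated by chromatography.

Step 12
Reactants: 18 C31 octaen-yne; 4 β-ring enol triflate
Product: 21 (3R,3'R,6'R)-β,ε-carotene-3,3'-diyl bis[(9Z,12Z,15Z)-octadeca-9,12,15-trienoate] (lutein di-α-linolenate), via alkenylzirconocene 19 (not isolated), via alkenylzinc chloride 20 (not isolated)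
Conditions: 18, Cp2Zr(H)Cl (1.1 equiv), THF, 0 °C → rt, dark; ZnCl2 (1.2 equiv), THF, 0 °C; then 4 (1.2 equiv), Pd2(dba)3 (2.5 mol %), P(2-furyl)3 (10 mol %), THF–NMP, 35 °C
Reagents that add atoms: none
Why: Cp2Zr(H)Cl adds syn across the terminal C7≡C8 alkyne of 18 with zirconium on C7, ZnCl2 exchanges zirconium for zinc, Pd(0) inserts into the C6–O bond of triflate 4, and transmetalation followed by reductive elimination forms C6–C7 with retention at both sp2 carbons. The closest known reaction type is the hydrozirconation/Negishi alkenyl–alkenyl coupling used for stereodefined polyenes, and palladium couplings of 2,6,6-trimethylcyclohexenyl triflates with polyenyl metals are established for this type of ring–chain bond. No ring is closed and no stereocentre is created; the one new stereoelement, the 7E alkene, is controlled by the syn, terminal-selective hydrometalation, while C3, C3' and C6' are spectators. The step needs chemoselectivity for the alkyne over the ester carbonyl, the internal polyene and the skipped Z-alkenes, which is secured because 18 holds one terminal alkyne and no terminal alkene and only about one equivalent of hydride is used. It also needs oxidative addition at the vinyl triflate to outrun ionisation of the allylic C3' ester, which the crowded trisubstituted C4'=C5' alkene and the weakly donating furylphosphine should ensure. The congestion at C6 (C1 gem-dimethyl, C5 methyl) is answered by the reactive, base-free zinc nucleophile, which allows coupling near room temperature so that esters and alkene geometries persist.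

Compound list
1 | (4R,6R)-4-hydroxy-2,2,6-trimethylcyclohexanone (actinol) | O[C@@H]1C[C@@H](C)C(=O)C(C)(C)C1 | starting material
2 | α-linolenic acid | CC/C=C\C/C=C\C/C=C\CCCCCCCC(=O)O | starting material
3 | (1R,5R)-3,3,5-trimethyl-4-oxocyclohexyl α-linolenate | CC/C=C\C/C=C\C/C=C\CCCCCCCC(=O)O[C@@H]1C[C@@H](C)C(=O)C(C)(C)C1 | intermediate
4 | (1R)-3,5,5-trimethyl-4-(trifluoromethylsulfonyloxy)cyclohex-3-en-1-yl α-linolenate | CC/C=C\C/C=C\C/C=C\CCCCCCCC(=O)O[C@@H]1CC(C)=C(OS(=O)(=O)C(F)(F)F)C(C)(C)C1 | intermediate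
5 | (±)-α-ionone | CC(=O)/C=C/C1C(C)=CCCC1(C)C | starting material
6 | (±)-3-oxo-α-ionone | CC(=O)/C=C/C1C(C)=CC(=O)CC1(C)C | intermediate
7 | (±)-4-[(1E)-3-hydroxy-3-methylpenta-1,4-dien-1-yl]-3,5,5-trimethylcyclohex-2-en-1-one, C9' epimers | C=CC(C)(O)/C=C/C1C(C)=CC(=O)CC1(C)C | intermediate
8 | (±)-trans-diol (racemate, both enantiomers written, C9' unspecified) | C=CC(C)(O)/C=C/[C@H]1C(C)=C[C@H](O)CC1(C)C.C=CC(C)(O)/C=C/[C@@H]1C(C)=C[C@@H](O)CC1(C)C | intermediate
9 | (3'R,6'R)-diol, (1R,4R)-4-[(1E)-3-hydroxy-3-methylpenta-1,4-dien-1-yl]-3,5,5-trimethylcyclohex-2-en-1-ol | C=CC(C)(O)/C=C/[C@H]1C(C)=C[C@H](O)CC1(C)C | intermediate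
10 | (1R,4R)-4-[(1E)-3-hydroxy-3-methylpenta-1,4-dien-1-yl]-3,5,5-trimethylcyclohex-2-en-1-yl α-linolenate | C=CC(C)(O)/C=C/[C@H]1C(C)=C[C@H](OC(=O)CCCCCCC/C=C\C/C=C\C/C=C\CC)CC1(C)C | intermediate
11 | ε-C15 triphenylphosphonium bromide | [Br-].C(/C=C(C)/C=C/[C@H]1C(C)=C[C@H](OC(=O)CCCCCCC/C=C\C/C=C\C/C=C\CC)CC1(C)C)[P+](c2ccccc2)(c3ccccc3)c4ccccc4 | intermediate
12 | (E)-3-methylpent-2-en-4-yn-1-ol | C#C/C(C)=C/CO | starting material
13 | [(2E)-3-methylpent-2-en-4-yn-1-yl]triphenylphosphonium bromide | [Br-].C#C/C(C)=C/C[P+](c1ccccc1)(c2ccccc2)c3ccccc3 | intermediate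
14 | (2E,4E,6E)-2,7-dimethylocta-2,4,6-trienedial | O=C/C(C)=C/C=C/C=C(C)/C=O | starting material
15 | C6 ylide from 13 | C#C/C(C)=C/[CH-][P+](c1ccccc1)(c2ccccc2)c3ccccc3 | intermediate
16 | (2E,4E,6E,8E,10E)-2,7,11-trimethyltrideca-2,4,6,8,10-pentaen-12-ynal | C#C/C(C)=C/C=C/C(C)=C/C=C/C=C(C)/C=O | intermediate
17 | C15 ylide from 11 | [CH-](/C=C(C)/C=C/[C@H]1C(C)=C[C@H](OC(=O)CCCCCCC/C=C\C/C=C\C/C=C\CC)CC1(C)C)[P+](c2ccccc2)(c3ccccc3)c4ccccc4 | intermediate
18 | C31 octaen-yne α-linolenate | C#C/C(C)=C/C=C/C(C)=C/C=C/C=C(C)/C=C/C=C(C)/C=C/[C@H]1C(C)=C[C@H](OC(=O)CCCCCCC/C=C\C/C=C\C/C=C\CC)CC1(C)C | intermediate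
19 | (7E)-C31 alkenylzirconocene chloride (Cp rings drawn σ-bound) | Cl[Zr](C1C=CC=C1)(C2C=CC=C2)/C=C/C(C)=C/C=C/C(C)=C/C=C/C=C(C)/C=C/C=C(C)/C=C/[C@H]3C(C)=C[C@H](OC(=O)CCCCCCC/C=C\C/C=C\C/C=C\CC)CC3(C)C | intermediate
20 | (7E)-C31 alkenylzinc chloride | Cl[Zn]/C=C/C(C)=C/C=C/C(C)=C/C=C/C=C(C)/C=C/C=C(C)/C=C/[C@H]1C(C)=C[C@H](OC(=O)CCCCCCC/C=C\C/C=C\C/C=C\CC)CC1(C)C | intermediate
21 | (3R,3'R,6'R)-lutein di-α-linolenate | CC/C=C\C/C=C\C/C=C\CCCCCCCC(=O)O[C@@H]1CC(C)=C(/C=C/C(C)=C/C=C/C(C)=C/C=C/C=C(C)/C=C/C=C(C)/C=C/[C@H]2C(C)=C[C@H](OC(=O)CCCCCCC/C=C\C/C=C\C/C=C\CC)CC2(C)C)C(C)(C)C1 | target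

Total step count: 12. Longest linear sequence: 8 steps (steps 3–8, 11 and 12, from 5).

Risk 1, step 12. The zirconium hydride may attack the ester. The coupling at the congested C6 may also be slower than protonolysis or homocoupling of the polyenylzinc. The fallback installs the metal earlier, on the ester-free C16 stage, and couples an isolated nucleophile. It sets out from 16. Palladium-catalysed hydrostannation (Bu3SnH, PdCl2(PPh3)2, THF, 0 °C) should give the stannyl hexaenal F1, from which the regioisomer can still be removed. Wittig reaction of F1 with 11 under the conditions of step 11 gives the C31 nonaenylstannane F2. A Stille coupling of F2 with 4 (Pd2(dba)3, AsPh3, NMP, 50 °C) comes back to the route at 21.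

Risk 2, step 5. Facial selectivity of the hydride delivery may be poor or reversed. The fallback sets C3' by SN2 inversion instead of by hydride approach. It sets out from 7, whose reduction then supplies the (±)-cis-diol F3. Lipase AK with vinyl acetate acylates its (3'S,6'R) enantiomer to the cis-acetate F4. K2CO3 in MeOH frees the (3'S,6'R)-diol F5. A Mitsunobu esterification of F5 with 2 (PPh3, DIAD, toluene, 0 °C) inverts C3' and comes back to the route at 10.

Risk 3, step 6. The lipase may discriminate the two enantiomers too weakly, or in the opposite sense. The fallback is a chemical resolution through diastereomers. It sets out from 8, which is esterified at C3' with (S)-O-methylmandelic acid (DCC, DMAP). This gives the (3'R,6'R)-mandelate F6 and the (3'S,6'S)-mandelate F7. The two are separated by chromatography and assigned by the mandelate NMR model. Methanolysis of F6 (K2CO3, MeOH) comes back to the route at 9.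

Further compounds
F1 | step 12 | (2E,4E,6E,8E,10E,12E)-2,7,11-trimethyl-13-(tributylstannyl)trideca-2,4,6,8,10,12-hexaenal | CCCC[Sn](CCCC)(CCCC)/C=C/C(C)=C/C=C/C(C)=C/C=C/C=C(C)/C=O
F2 | step 12 | (1R,4R)-3,5,5-trimethyl-4-[(all-E)-3,7,12,16-tetramethyl-18-(tributylstannyl)octadeca-1,3,5,7,9,11,13,15,17-nonaen-1-yl]cyclohex-2-en-1-yl α-linolenate | CCCC[Sn](CCCC)(CCCC)/C=C/C(C)=C/C=C/C(C)=C/C=C/C=C(C)/C=C/C=C(C)/C=C/[C@H]1C(C)=C[C@H](OC(=O)CCCCCCC/C=C\C/C=C\C/C=C\CC)CC1(C)C
F3 | step 5 | (±)-cis-diol (racemate, both enantiomers written, C9' unspecified) | C=CC(C)(O)/C=C/[C@H]1C(C)=C[C@@H](O)CC1(C)C.C=CC(C)(O)/C=C/[C@@H]1C(C)=C[C@H](O)CC1(C)C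
F4 | step 5 | (1S,4R)-4-[(1E)-3-hydroxy-3-methylpenta-1,4-dien-1-yl]-3,5,5-trimethylcyclohex-2-en-1-yl acetate | C=CC(C)(O)/C=C/[C@H]1C(C)=C[C@@H](OC(C)=O)CC1(C)C
F5 | step 5 | (1S,4R)-4-[(1E)-3-hydroxy-3-methylpenta-1,4-dien-1-yl]-3,5,5-trimethylcyclohex-2-en-1-ol | C=CC(C)(O)/C=C/[C@H]1C(C)=C[C@@H](O)CC1(C)C
F6 | step 6 | (3'R,6'R)-diol 3'-[(S)-O-methylmandelate] | C=CC(C)(O)/C=C/[C@H]1C(C)=C[C@H](OC(=O)[C@@H](OC)c2ccccc2)CC1(C)C
F7 | step 6 | (3'S,6'S)-diol 3'-[(S)-O-methylmandelate] | C=CC(C)(O)/C=C/[C@@H]1C(C)=C[C@@H](OC(=O)[C@@H](OC)c2ccccc2)CC1(C)C
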